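**Retrosynthetic overview**

1. Target 24 comes from protected flavanone 23 by one global hydrogenolysis (three aryl benzyl ethers and the benzylidene acetal of the side-chain 1,3-diol).
2. Ring C of 23 is made last, in the key step, by joining O1 to C8a and C4 to C4a. The alkoxide released from the (S)-β-silyloxy morpholine amide 13 (carrying C2, C3, C4, ring B and the side chain) is annulated onto 3,5-bis(benzyloxy)benzyne (ring A), released from silyl triflate 18.
3. Enabling feature: ring A is a phloroglucinol ring in which O-5 sits on the carbon next to C4a while C8, next to C8a, carries only hydrogen. In the C4a≡C8a aryne the C5 oxygen therefore steers the oxygen nucleophile to C8a and leaves the carbanion at C4a. The 1,3-relationship of O1 and the C4 carbonyl in ring C then makes the acyl capture a six-membered closure.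
4. C2 (S) comes from asymmetric transfer hydrogenation of β-keto amide 11 (Claisen condensation of aryl ester 8 with 4-acetylmorpholine). The threo (R,R) side chain comes from an Evans syn-glycolate aldol of aryloxyacetyl imide 3 (from methyl syringate) with 4-(benzyloxy)benzaldehyde.
5. Ring order: ring A, ring B and the p-oxyphenyl ring are bought as arenes; the temporary 1,3-dioxane ring is formed in step 4 and ring C in step 10.

Key step: step 10

Assumption: 3,5-bis(benzyloxy)phenol (14) and (S)-4-benzyl-3-(chloroacetyl)oxazolidin-2-one (2) are treated as catalogue compounds, and the configuration at C4 of the transient hemiaminal 22 is immaterial and left undefined.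

**Route**

Step 1
Reactants: 1 methyl 4-hydroxy-3,5-dimethoxybenzoate (methyl syringate); 2 (S)-4-benzyl-3-(chloroacetyl)oxazolidin-2-one
Product: 3 methyl 4-{2-[(4S)-4-benzyl-2-oxooxazolidin-3-yl]-2-oxoethoxy}-3,5-dimethoxybenzoate
Conditions: K2CO3, NaI (cat.), MeCN, 40 °C
Reagents that add atoms: none
Why: Williamson etherification, in which the acidic, ester-conjugated phenoxide displaces the halide of the activated α-halo imide (iodide-assisted SN2) faster than it attacks the imide carbonyl; no stereocenter is touched.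

Step 2
Reactants: 3 methyl 4-{2-[(4S)-4-benzyl-2-oxooxazolidin-3-yl]-2-oxoethoxy}-3,5-dimethoxybenzoate; 4 4-(benzyloxy)benzaldehyde
Product: 6 methyl 4-{[(2S,3R)-1-[(4S)-4-benzyl-2-oxooxazolidin-3-yl]-3-[4-(benzyloxy)phenyl]-3-hydroxy-1-oxopropan-2-yl]oxy}-3,5-dimethoxybenzoate, via dibutylboron (Z)-enolate 5 (not isolated)
Conditions: Bu2BOTf, iPr2NEt, CH2Cl2, −78 to 0 °C; then 4, −78 to 0 °C; pH 7 buffer, MeOH, H2O2, 0 °C
Reagents that add atoms: none
Why: Evans syn-glycolate aldol reaction, in which the (Z)-boron enolate reacts through a closed chair transition state with one enolate face blocked by the benzyl group of the (S)-auxiliary, which should set the (2S,3R) syn pair that becomes the (R,R) threo diol; the aryl methyl ester is inert.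

Step 3
Reactants: 6 methyl 4-{[(2S,3R)-1-[(4S)-4-benzyl-2-oxooxazolidin-3-yl]-3-[4-(benzyloxy)phenyl]-3-hydroxy-1-oxopropan-2-yl]oxy}-3,5-dimethoxybenzoate
Product: 7 methyl 4-{[(1R,2R)-1-[4-(benzyloxy)phenyl]-1,3-dihydroxypropan-2-yl]oxy}-3,5-dimethoxybenzoate
Conditions: NaBH4, THF/H2O, 0 °C to rt
Reagents that add atoms: none
Why: Reductive cleavage of the N-acyl oxazolidinone by borohydride, which should reduce the activated imide carbonyl to the primary alcohol while the electron-rich methyl benzoate is left alone and both stereocenters are retained.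

Step 4
Reactants: 7 methyl 4-{[(1R,2R)-1-[4-(benzyloxy)phenyl]-1,3-dihydroxypropan-2-yl]oxy}-3,5-dimethoxybenzoate
Product: 8 methyl 4-{[(2S,4R,5R)-4-[4-(benzyloxy)phenyl]-2-phenyl-1,3-dioxan-5-yl]oxy}-3,5-dimethoxybenzoate
Conditions: PhCH(OMe)2, camphorsulfonic acid (cat.), CH2Cl2, 4 Å MS, rt
Reagents that add atoms: benzaldehyde dimethyl acetal, COC(OC)c1ccccc1
Why: Acid-catalysed transacetalisation to the six-membered benzylidene acetal under thermodynamic control, which should place the 2-phenyl group equatorial and cis to the equatorial 4-aryl group (5-aryloxy axial, as the threo diol requires) and so fix the acetal carbon as (2S).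

Step 5
Reactants: 8 methyl 4-{[(2S,4R,5R)-4-[4-(benzyloxy)phenyl]-2-phenyl-1,3-dioxan-5-yl]oxy}-3,5-dimethoxybenzoate; 9 4-acetylmorpholine
Product: 11 1-(4-{[(2S,4R,5R)-4-[4-(benzyloxy)phenyl]-2-phenyl-1,3-dioxan-5-yl]oxy}-3,5-dimethoxyphenyl)-3-(morpholin-4-yl)propane-1,3-dione, via lithium amide enolate 10 (not isolated)
Conditions: LiN(iPr)2 (excess), THF, −78 °C; then 8, −78 to 0 °C; aq. NH4Cl
Reagents that add atoms: none
Why: Crossed Claisen condensation of the amide enolate with the non-enolisable aryl ester, driven to completion by deprotonation of the β-keto amide formed; the acetal and the ethers are inert to the base.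

Step 6
Reactants: 11 1-(4-{[(2S,4R,5R)-4-[4-(benzyloxy)phenyl]-2-phenyl-1,3-dioxan-5-yl]oxy}-3,5-dimethoxyphenyl)-3-(morpholin-4-yl)propane-1,3-dione
Product: 12 (3S)-3-(4-{[(2S,4R,5R)-4-[4-(benzyloxy)phenyl]-2-phenyl-1,3-dioxan-5-yl]oxy}-3,5-dimethoxyphenyl)-3-hydroxy-1-(morpholin-4-yl)propan-1-one
Conditions: RuCl[(S,S)-TsDPEN](p-cymene) (cat.), HCO2H/Et3N (5:2), EtOAc, 40 °C
Reagents that add atoms: none
Why: Noyori–Ikariya asymmetric transfer hydrogenation of an aryl β-keto amide, in which the (S,S)-catalyst is expected, as with aryl alkyl ketones, to deliver hydride to the face that gives the (S)-carbinol (the future C2) under catalyst control, the existing stereocenters being remote.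

Step 7
Reactants: 12 (3S)-3-(4-{[(2S,4R,5R)-4-[4-(benzyloxy)phenyl]-2-phenyl-1,3-dioxan-5-yl]oxy}-3,5-dimethoxyphenyl)-3-hydroxy-1-(morpholin-4-yl)propan-1-one
Product: 13 (3S)-3-(4-{[(2S,4R,5R)-4-[4-(benzyloxy)phenyl]-2-phenyl-1,3-dioxan-5-yl]oxy}-3,5-dimethoxyphenyl)-1-(morpholin-4-yl)-3-[(trimethylsilyl)oxy]propan-1-one
Conditions: Me3SiCl, imidazole, CH2Cl2, 0 °C; non-aqueous work-up
Reagents that add atoms: chlorotrimethylsilane, C[Si](C)(C)Cl
Why: Standard O-silylation of a secondary alcohol, which stores the only nucleophilic oxygen as a fluoride-labile, proton-free alkoxide precursor without touching the stereocenter.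

Step 8
Reactants: 14 3,5-bis(benzyloxy)phenol
Product: 15 3,5-bis(benzyloxy)-2-bromophenol
Conditions: NBS, iPr2NH (cat.), CH2Cl2, −78 to 0 °C
Reagents that add atoms: N-bromosuccinimide, O=C1CCC(=O)N1Br
Why: Amine-catalysed ortho-selective electrophilic bromination of a phenol, in which the hydrogen-bonded N-bromoamine should deliver bromine next to the hydroxyl group (the two ortho positions are equivalent) in preference to the para position.

Step 9
Reactants: 15 3,5-bis(benzyloxy)-2-bromophenol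
Product: 18 3,5-bis(benzyloxy)-2-(trimethylsilyl)phenyl trifluoromethanesulfonate, via aryl trimethylsilyl ether 16 (not isolated), via lithium 2-silylphenolate 17 (not isolated)
Conditions: (Me3Si)2NH, THF, 65 °C, evaporate; n-BuLi, THF, −78 °C; Tf2O, −78 °C
Reagents that add atoms: hexamethyldisilazane, C[Si](C)(C)N[Si](C)(C)C; trifluoromethanesulfonic anhydride, O=S(=O)(OS(=O)(=O)C(F)(F)F)C(F)(F)F
Why: Standard sequence to 2-(trimethylsilyl)aryl triflates: O-silylation, bromine–lithium exchange with anionic 1,3 O-to-C silyl shift (retro-Brook rearrangement) to the phenolate, and O-triflation, all at a temperature at which the benzyl ethers are not metalated.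

Step 10
Reactants: 13 (3S)-3-(4-{[(2S,4R,5R)-4-[4-(benzyloxy)phenyl]-2-phenyl-1,3-dioxan-5-yl]oxy}-3,5-dimethoxyphenyl)-1-(morpholin-4-yl)-3-[(trimethylsilyl)oxy]propan-1-one; 18 3,5-bis(benzyloxy)-2-(trimethylsilyl)phenyl trifluoromethanesulfonate
Product: 23 (2S)-5,7-bis(benzyloxy)-2-(4-{[(2S,4R,5R)-4-[4-(benzyloxy)phenyl]-2-phenyl-1,3-dioxan-5-yl]oxy}-3,5-dimethoxyphenyl)chroman-4-one, via caesium alkoxide 19 (not isolated), via 3,5-bis(benzyloxy)benzyne 20 (not isolated), via aryl anion 21 (not isolated), via hemiaminal alkoxide 22 (not isolated)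
Conditions: CsF, 18-crown-6, THF, 0 °C; then 18 (slow addition), 0 °C to rt; aq. NH4Cl
Reagents that add atoms: none
Why: Proposed new method: fluoride first removes the O-SiMe3 group of 13 to give the proton-free caesium alkoxide 19 and then triggers 1,2-elimination of 18 to aryne 20; the alkoxide adds to the aryne carbon remote from the flanking benzyloxy group (the future C8a), the aryl anion 21 so formed next to that benzyloxy group (the future C4a) attacks the morpholine amide carbonyl, and the hemiaminal alkoxide 22 keeps the carbonyl masked until the mildly acidic quench releases ketone 23 and morpholine. The closest known reaction types are the fluoride-mediated annulation of arynes with methyl salicylates and anthranilates to xanthones and acridones (heteroatom arylation followed by intramolecular acyl capture) and the acylation of aryl anions by tertiary amides in Parham-type and anionic Fries-type cyclisations; new here are a secondary aliphatic alkoxide as the nucleophile and a tertiary amide as the acyl acceptor. Ring C is closed by intermolecular O–C(aryl) bond formation followed by a 6-exo-trig attack of the aryl anion on the amide carbonyl. No stereocenter is created: C2 comes from step 6 and keeps its configuration because none of its bonds is broken, and the amide, unlike an ester, disfavours retro-aldol cleavage of the alkoxide and keeps the finished chromanone out of reach of base-induced retro-oxa-Michael ring opening. The step needs regioselective addition to the unsymmetrical aryne, which the inductively withdrawing C5 alkoxy group and the aryne distortion it causes should secure, and it needs carbonyl capture to outrun protonation of the aryl anion, which the aprotic unmasking of the alkoxide from its silyl ether (no O–H present) and THF as solvent should secure.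

Step 11
Reactants: 23 (2S)-5,7-bis(benzyloxy)-2-(4-{[(2S,4R,5R)-4-[4-(benzyloxy)phenyl]-2-phenyl-1,3-dioxan-5-yl]oxy}-3,5-dimethoxyphenyl)chroman-4-one
Product: 24 (2S)-5,7-dihydroxy-2-(4-{[(1R,2R)-1,3-dihydroxy-1-(4-hydroxyphenyl)propan-2-yl]oxy}-3,5-dimethoxyphenyl)chroman-4-one
Conditions: H2 (1 atm), 10% Pd/C, EtOAc/MeOH, rt
Reagents that add atoms: none
Why: Catalytic hydrogenolysis of the three aryl benzyl ethers and the benzylidene acetal, which under neutral conditions should be much faster than cleavage of the secondary benzylic carbinol C–O bond, of the C2–O1 bond or reduction of the aryl ketone, so that all three stereocenters are retained.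

**Compound list**

1 | methyl 4-hydroxy-3,5-dimethoxybenzoate (methyl syringate) | COC(=O)c1cc(OC)c(O)c(OC)c1 | starting material
2 | (S)-4-benzyl-3-(chloroacetyl)oxazolidin-2-one | O=C(CCl)N1[C@@H](Cc2ccccc2)COC1=O | starting material
3 | methyl 4-{2-[(4S)-4-benzyl-2-oxooxazolidin-3-yl]-2-oxoethoxy}-3,5-dimethoxybenzoate | COC(=O)c1cc(OC)c(OCC(=O)N2[C@@H](Cc3ccccc3)COC2=O)c(OC)c1 | intermediate
4 | 4-(benzyloxy)benzaldehyde | O=Cc1ccc(OCc2ccccc2)cc1 | starting material
5 | dibutylboron (Z)-enolate of 3, formed in situ | COC(=O)c1cc(OC)c(O/C=C(\OB(CCCC)CCCC)N2[C@@H](Cc3ccccc3)COC2=O)c(OC)c1 | intermediate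
6 | methyl 4-{[(2S,3R)-1-[(4S)-4-benzyl-2-oxooxazolidin-3-yl]-3-[4-(benzyloxy)phenyl]-3-hydroxy-1-oxopropan-2-yl]oxy}-3,5-dimethoxybenzoate | COC(=O)c1cc(OC)c(O[C@@H]([C@H](O)c2ccc(OCc3ccccc3)cc2)C(=O)N2[C@@H](Cc3ccccc3)COC2=O)c(OC)c1 | intermediate
7 | methyl 4-{[(1R,2R)-1-[4-(benzyloxy)phenyl]-1,3-dihydroxypropan-2-yl]oxy}-3,5-dimethoxybenzoate | COC(=O)c1cc(OC)c(O[C@H](CO)[C@H](O)c2ccc(OCc3ccccc3)cc2)c(OC)c1 | intermediate
8 | methyl 4-{[(2S,4R,5R)-4-[4-(benzyloxy)phenyl]-2-phenyl-1,3-dioxan-5-yl]oxy}-3,5-dimethoxybenzoate | COC(=O)c1cc(OC)c(O[C@@H]2CO[C@H](c3ccccc3)O[C@@H]2c2ccc(OCc3ccccc3)cc2)c(OC)c1 | intermediate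
9 | 4-acetylmorpholine | CC(=O)N1CCOCC1 | starting material
10 | lithium enolate of 4-acetylmorpholine, formed in situ | C=C(O[Li])N1CCOCC1 | intermediate
11 | 1-(4-{[(2S,4R,5R)-4-[4-(benzyloxy)phenyl]-2-phenyl-1,3-dioxan-5-yl]oxy}-3,5-dimethoxyphenyl)-3-(morpholin-4-yl)propane-1,3-dione | O=C(CC(=O)N1CCOCC1)c1cc(OC)c(O[C@@H]2CO[C@H](c3ccccc3)O[C@@H]2c2ccc(OCc3ccccc3)cc2)c(OC)c1 | intermediate
12 | (3S)-3-(4-{[(2S,4R,5R)-4-[4-(benzyloxy)phenyl]-2-phenyl-1,3-dioxan-5-yl]oxy}-3,5-dimethoxyphenyl)-3-hydroxy-1-(morpholin-4-yl)propan-1-one | O[C@@H](CC(=O)N1CCOCC1)c1cc(OC)c(O[C@@H]2CO[C@H](c3ccccc3)O[C@@H]2c2ccc(OCc3ccccc3)cc2)c(OC)c1 | intermediate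
13 | (3S)-3-(4-{[(2S,4R,5R)-4-[4-(benzyloxy)phenyl]-2-phenyl-1,3-dioxan-5-yl]oxy}-3,5-dimethoxyphenyl)-1-(morpholin-4-yl)-3-[(trimethylsilyl)oxy]propan-1-one | C[Si](C)(C)O[C@@H](CC(=O)N1CCOCC1)c1cc(OC)c(O[C@@H]2CO[C@H](c3ccccc3)O[C@@H]2c2ccc(OCc3ccccc3)cc2)c(OC)c1 | intermediate
14 | 3,5-bis(benzyloxy)phenol | Oc1cc(OCc2ccccc2)cc(OCc2ccccc2)c1 | starting material
15 | 3,5-bis(benzyloxy)-2-bromophenol | Oc1cc(OCc2ccccc2)cc(OCc2ccccc2)c1Br | intermediate
16 | [3,5-bis(benzyloxy)-2-bromophenoxy]trimethylsilane, formed in situ | C[Si](C)(C)Oc1cc(OCc2ccccc2)cc(OCc2ccccc2)c1Br | intermediate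
17 | lithium 3,5-bis(benzyloxy)-2-(trimethylsilyl)phenolate, formed in situ | [Li+].[O-]c1cc(OCc2ccccc2)cc(OCc2ccccc2)c1[Si](C)(C)C | intermediate
18 | 3,5-bis(benzyloxy)-2-(trimethylsilyl)phenyl trifluoromethanesulfonate | C[Si](C)(C)c1c(OS(=O)(=O)C(F)(F)F)cc(OCc2ccccc2)cc1OCc1ccccc1 | intermediate
19 | caesium (1S)-alkoxide of 12, formed in situ | [Cs+].[O-][C@@H](CC(=O)N1CCOCC1)c1cc(OC)c(O[C@@H]2CO[C@H](c3ccccc3)O[C@@H]2c2ccc(OCc3ccccc3)cc2)c(OC)c1 | intermediate
20 | 3,5-bis(benzyloxy)benzyne (1,2-didehydro-3,5-bis(benzyloxy)benzene), formed in situ | C1#CC(OCc2ccccc2)=CC(OCc2ccccc2)=C1 | intermediate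
21 | caesium 2-{[(1S)-1-aryl-3-(morpholin-4-yl)-3-oxopropyl]oxy}-4,6-bis(benzyloxy)phenide (aryl anion after O-arylation), formed in situ | [Cs+].O=C(C[C@H](Oc1cc(OCc2ccccc2)cc(OCc2ccccc2)[c-]1)c1cc(OC)c(O[C@@H]2CO[C@H](c3ccccc3)O[C@@H]2c2ccc(OCc3ccccc3)cc2)c(OC)c1)N1CCOCC1 | intermediate
22 | caesium (2S)-5,7-bis(benzyloxy)-4-(morpholin-4-yl)-2-aryl-chroman-4-olate (hemiaminal alkoxide, C4 undefined), formed in situ | [Cs+].COc1cc([C@@H]2CC([O-])(N3CCOCC3)c3c(OCc4ccccc4)cc(OCc4ccccc4)cc3O2)cc(OC)c1O[C@@H]1CO[C@H](c2ccccc2)O[C@@H]1c1ccc(OCc2ccccc2)cc1 | intermediate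
23 | (2S)-5,7-bis(benzyloxy)-2-(4-{[(2S,4R,5R)-4-[4-(benzyloxy)phenyl]-2-phenyl-1,3-dioxan-5-yl]oxy}-3,5-dimethoxyphenyl)chroman-4-one | COc1cc([C@@H]2CC(=O)c3c(OCc4ccccc4)cc(OCc4ccccc4)cc3O2)cc(OC)c1O[C@@H]1CO[C@H](c2ccccc2)O[C@@H]1c1ccc(OCc2ccccc2)cc1 | intermediate
24 | (2S)-5,7-dihydroxy-2-(4-{[(1R,2R)-1,3-dihydroxy-1-(4-hydroxyphenyl)propan-2-yl]oxy}-3,5-dimethoxyphenyl)chroman-4-one | COc1cc([C@@H]2CC(=O)c3c(O)cc(O)cc3O2)cc(OC)c1O[C@H](CO)[C@H](O)c1ccc(O)cc1 | target

**Step count and risks**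

Total step count: 11. Longest linear sequence: 9 steps (steps 1 to 7, then 10 and 11); steps 8 and 9 form the two-step side branch to 18.

Steps most likely to fail:

Step 10 (proposed new method). The aryl anion may be protonated before it reaches the amide, giving plain O-arylation. The alkoxide may fragment by retro-aldol cleavage, or the C2 configuration may erode during work-up. Fallback, from 11 back to 23, with known reactions only: 11 is reduced with the enantiomeric catalyst RuCl[(R,R)-TsDPEN](p-cymene) in HCO2H/Et3N to the (3R)-configured β-hydroxy morpholine amide F1. Mitsunobu etherification of this alcohol with bromophenol 15 (PPh3, DIAD, THF, 0 °C) should give, with inversion, the (3S)-configured 2-bromoaryl ether F2. Bromine–lithium exchange (n-BuLi, THF, −78 °C) and Parham cyclisation of the aryllithium onto the morpholine amide should then give 23 after aqueous NH4Cl. In this variant the ring oxygen is joined to C2 instead of to ring A, and the aryl–carbonyl bond is made by a classical anionic cyclisation.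

Step 11. Over-reduction may occur: hydrogenolytic loss of the benzylic carbinol oxygen (directly or through the 4-aryl-1,3-dioxane), cleavage of the C2–O1 bond, or reduction of the ketone. Fallback, from 23 to 24, with the deprotection split into a non-reductive and a short reductive stage: the benzylidene acetal of 23 is hydrolysed first (AcOH/H2O 4:1, 40 °C) to the tris(benzyl ether) diol F3. Only the three fast-reacting aryl benzyl ethers of F3 are then removed by catalytic transfer hydrogenolysis (10% Pd/C, cyclohexa-1,4-diene, EtOH, rt), which should give 24.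

Step 5. C-acylation of the amide enolate by the electron-rich, poorly electrophilic benzoate may be incomplete, with proton transfer returning the starting ester. Fallback, from 8 back to 11: the ester is saponified (LiOH, THF/H2O) to the carboxylic acid F4. The acid is condensed with Meldrum's acid (DCC, DMAP, CH2Cl2) to the acyl Meldrum's acid F5. Heating F5 with morpholine in toluene should give β-keto amide 11 by aminolysis with loss of acetone and carbon dioxide.

Further compounds
F1 | step 10 | (3R)-3-(4-{[(2S,4R,5R)-4-[4-(benzyloxy)phenyl]-2-phenyl-1,3-dioxan-5-yl]oxy}-3,5-dimethoxyphenyl)-3-hydroxy-1-(morpholin-4-yl)propan-1-one | O[C@H](CC(=O)N1CCOCC1)c1cc(OC)c(O[C@@H]2CO[C@H](c3ccccc3)O[C@@H]2c2ccc(OCc3ccccc3)cc2)c(OC)c1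
F2 | step 10 | (3S)-3-[3,5-bis(benzyloxy)-2-bromophenoxy]-3-(4-{[(2S,4R,5R)-4-[4-(benzyloxy)phenyl]-2-phenyl-1,3-dioxan-5-yl]oxy}-3,5-dimethoxyphenyl)-1-(morpholin-4-yl)propan-1-one | Brc1c(OCc2ccccc2)cc(OCc2ccccc2)cc1O[C@@H](CC(=O)N1CCOCC1)c1cc(OC)c(O[C@@H]2CO[C@H](c3ccccc3)O[C@@H]2c2ccc(OCc3ccccc3)cc2)c(OC)c1
F3 | step 11 | (2S)-5,7-bis(benzyloxy)-2-(4-{[(1R,2R)-1-[4-(benzyloxy)phenyl]-1,3-dihydroxypropan-2-yl]oxy}-3,5-dimethoxyphenyl)chroman-4-one | COc1cc([C@@H]2CC(=O)c3c(OCc4ccccc4)cc(OCc4ccccc4)cc3O2)cc(OC)c1O[C@H](CO)[C@H](O)c1ccc(OCc2ccccc2)cc1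
F4 | step 5 | 4-{[(2S,4R,5R)-4-[4-(benzyloxy)phenyl]-2-phenyl-1,3-dioxan-5-yl]oxy}-3,5-dimethoxybenzoic acid | OC(=O)c1cc(OC)c(O[C@@H]2CO[C@H](c3ccccc3)O[C@@H]2c2ccc(OCc3ccccc3)cc2)c(OC)c1
F5 | step 5 | 5-[(4-{[(2S,4R,5R)-4-[4-(benzyloxy)phenyl]-2-phenyl-1,3-dioxan-5-yl]oxy}-3,5-dimethoxyphenyl)(hydroxy)methylidene]-2,2-dimethyl-1,3-dioxane-4,6-dione | CC1(C)OC(=O)C(C(=O)O1)=C(O)c1cc(OC)c(O[C@@H]2CO[C@H](c3ccccc3)O[C@@H]2c2ccc(OCc3ccccc3)cc2)c(OC)c1
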